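**Plan**

1. Locants: tetralone C1–C8a, ring A = C4a/C5–C8/C8a, ring B = C1–C4/C4a/C8a, primed locants = naphthalene. The retrosynthesis first removes three benzyl ethers, then opens ring B at C1–C8a to give siloxy alkyne 12.
2. Further cuts: C2 is excised (Kowalski homologation forward) to give ester 9; C4–C4a is cut (conjugate arylation) to give naphthyl acrylate 5 and ring A boronate 8; C4–C1' is cut (Heck reaction) to give bromide 3.
3. Forward order: naphthalene piece (bromination, benzylation, Heck), ring A joined at C4, chain lengthened by one carbon as a siloxy alkyne, ring B closed last, then hydrogenolysis.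
4. Stereochemistry: the only stereocenter, C4 (S), is set in step 6 by a chiral diene–rhodium catalyst (aryl to the Si face of the enoate β-carbon) and is not touched afterwards.
5. Feature used by the key step: C1 is at the acyl oxidation level, and C8a is the one free ring A carbon next to the side chain and lies ortho to the C8 oxygen. C1 can therefore be carried as the oxygen-bearing carbon of a siloxy alkyne, whose protonation gives a ketenium ion that ring A captures at C8a under catalytic acid.

Key step: step 8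

Assumption: the sense of induction of the rhodium–diene catalyst in step 6 is taken from the model established for E-configured enones and enoates; if correlation of 9 shows the opposite configuration, the enantiomeric ligand is used and nothing else changes. 5-Methoxynaphthalen-1-ol, ethyl acrylate and 2-bromobenzene-1,4-diol are taken as commercial.

**Route**

Step 1
Reactants: 1 5-methoxynaphthalen-1-ol
Product: 2 4-bromo-5-methoxynaphthalen-1-ol
Conditions: NBS (1.0 equiv), MeCN, −20 °C to 0 °C, dark
Reagents that add atoms: N-bromosuccinimide, O=C1CCC(=O)N1Br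
Why: Electrophilic aromatic bromination: the free hydroxyl makes its own ring the more reactive one and should direct NBS to C4, the α position para to it, as in the para bromination of 1-naphthol; the peri methoxy group is tolerated as in 1,5-dialkoxynaphthalenes.

Step 2
Reactants: 2 4-bromo-5-methoxynaphthalen-1-ol
Product: 3 1-(benzyloxy)-4-bromo-5-methoxynaphthalene
Conditions: BnBr, K2CO3, DMF, rt
Reagents that add atoms: benzyl bromide, BrCc1ccccc1
Why: Williamson ether synthesis masks the naphthol as a benzyl ether that should survive palladium coupling, organolithium reagents and the catalytic acid of step 8 and leaves by hydrogenolysis at the end.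

Step 3
Reactants: 3 1-(benzyloxy)-4-bromo-5-methoxynaphthalene; 4 ethyl acrylate
Product: 5 ethyl (2E)-3-[4-(benzyloxy)-8-methoxynaphthalen-1-yl]prop-2-enoate
Conditions: Pd(OAc)2 (5 mol %), P(o-tol)3, Et3N, DMF, 110 °C
Reagents that add atoms: none
Why: Mizoroki–Heck reaction: oxidative addition of the aryl bromide, syn insertion of the acrylate and syn β-hydride elimination should give the E enoate only.

Step 4
Reactants: 6 2-bromobenzene-1,4-diol
Product: 7 1,4-bis(benzyloxy)-2-bromobenzene
Conditions: BnBr (2.2 equiv), K2CO3, DMF, 50 °C, under argon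
Reagents that add atoms: benzyl bromide, BrCc1ccccc1
Why: Double Williamson ether synthesis under inert gas (the hydroquinone dianion is air-sensitive) gives the ring A building block with both oxygens benzylated.

Step 5
Reactants: 7 1,4-bis(benzyloxy)-2-bromobenzene
Product: 8 2-[2,5-bis(benzyloxy)phenyl]-4,4,5,5-tetramethyl-1,3,2-dioxaborolane
Conditions: B2pin2, PdCl2(dppf) (3 mol %), KOAc, dioxane, 90 °C
Reagents that add atoms: bis(pinacolato)diboron, CC1(C)OB(OC1(C)C)B1OC(C)(C)C(C)(C)O1
Why: Miyaura borylation with zerovalent palladium formed in situ tolerates the ortho benzyloxy group and gives a storable boronate.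

Step 6
Reactants: 5 ethyl (2E)-3-[4-(benzyloxy)-8-methoxynaphthalen-1-yl]prop-2-enoate; 8 2-[2,5-bis(benzyloxy)phenyl]-4,4,5,5-tetramethyl-1,3,2-dioxaborolane
Product: 9 ethyl (3S)-3-[2,5-bis(benzyloxy)phenyl]-3-[4-(benzyloxy)-8-methoxynaphthalen-1-yl]propanoate
Conditions: [RhCl(C2H4)2]2 (2.5 mol %), (1S,4S)-2,5-diphenylbicyclo[2.2.2]octa-2,5-diene (5.5 mol %), KOH (0.5 equiv), dioxane–H2O 10:1, 50 °C; 8 (2.5 equiv)
Reagents that add atoms: none
Why: Hayashi–Miyaura asymmetric 1,4-addition: the aryl–rhodium species formed by transmetalation from 8 inserts the enoate, and the C2-symmetric diene ligand should let the aryl group reach only the Si face of C3, which sets the (S) center (the later C4) before hydrolysis of the oxa-π-allyl rhodium species releases 9.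

Step 7
Reactants: 9 ethyl (3S)-3-[2,5-bis(benzyloxy)phenyl]-3-[4-(benzyloxy)-8-methoxynaphthalen-1-yl]propanoate
Product: 12 {[(4S)-4-[2,5-bis(benzyloxy)phenyl]-4-[4-(benzyloxy)-8-methoxynaphthalen-1-yl]but-1-yn-1-yl]oxy}tri(propan-2-yl)silane, via lithium dibromoenolate 10 (not isolated), via lithium ynolate 11 (not isolated)
Conditions: CH2Br2, lithium 2,2,6,6-tetramethylpiperidide, THF, −78 °C; LiN(SiMe3)2, −78 °C; n-BuLi, −78 °C to 0 °C; TIPSOTf, −78 °C to 0 °C
Reagents that add atoms: dibromomethane, BrCBr; triisopropylsilyl trifluoromethanesulfonate, CC(C)[Si](OS(=O)(=O)C(F)(F)F)(C(C)C)C(C)C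
Why: Kowalski ester homologation stopped at the ynolate: dibromomethyllithium adds to the ester, loss of ethoxide and deprotonation give 10, bromine–lithium exchange and a Fritsch–Buttenberg–Wiechell-type 1,2-shift give 11, and O-silylation gives the siloxy alkyne, while the stereocenter lies two carbons from the reacting center and is not deprotonated.

Step 8
Reactants: 12 {[(4S)-4-[2,5-bis(benzyloxy)phenyl]-4-[4-(benzyloxy)-8-methoxynaphthalen-1-yl]but-1-yn-1-yl]oxy}tri(propan-2-yl)silane
Product: 14 (4S)-5,8-bis(benzyloxy)-4-[4-(benzyloxy)-8-methoxynaphthalen-1-yl]-3,4-dihydronaphthalen-1(2H)-one, via enol silyl ether 13 (not isolated)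
Conditions: HNTf2 (10 mol %), CH2Cl2, −40 °C to rt; then TBAF, AcOH, THF, 0 °C
Reagents that add atoms: none
Why: HNTf2 protonates the electron-rich alkyne of 12 at C2 and gives a silyl ketenium ion whose sp carbon C1 is an acylium equivalent; ring A attacks it through C8a, the arenium ion returns its proton to the triflimide, and the first product is enol silane 13, which fluoride cleaves to ketone 14. The closest known reaction type is the Brønsted acid-promoted carbocyclization of 1-siloxy-1-alkynes with arenes to tetralone enol silyl ethers. Ring B closes in the 6-endo-dig mode with respect to the C1=C2 bond of the ketenium ion (6-exo with respect to its C=O bond). No stereocenter is formed; C4 was set in step 6, is not conjugated with the cation and should keep its (S) configuration because only catalytic acid and buffered fluoride are present. The selectivity needed is the site of arylation: C8a is ortho to the C8 benzyloxy group, which stabilizes the arenium ion directly, whereas the competing C2' of the naphthalene is meta to its benzyloxy group and the other ortho position of ring A (C5) is blocked, so closure onto C8a should dominate.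

Step 9
Reactants: 14 (4S)-5,8-bis(benzyloxy)-4-[4-(benzyloxy)-8-methoxynaphthalen-1-yl]-3,4-dihydronaphthalen-1(2H)-one
Product: 15 (4S)-5,8-dihydroxy-4-(4-hydroxy-8-methoxynaphthalen-1-yl)-3,4-dihydronaphthalen-1(2H)-one
Conditions: H2 (1 atm), 10% Pd/C, EtOAc–MeOH, rt; work-up under argon
Reagents that add atoms: none
Why: Hydrogenolysis of the three aryl benzyl ethers over palladium should be much faster than reduction of the hydrogen-bonded aryl ketone or cleavage of the methyl ether, and nothing in the medium can epimerize C4.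

**Compound list**

1 | 5-methoxynaphthalen-1-ol | COc1cccc2c(O)cccc12 | starting material
2 | 4-bromo-5-methoxynaphthalen-1-ol | COc1cccc2c(O)ccc(Br)c12 | intermediate
3 | 1-(benzyloxy)-4-bromo-5-methoxynaphthalene | COc1cccc2c(OCc3ccccc3)ccc(Br)c12 | intermediate
4 | ethyl acrylate | C=CC(=O)OCC | starting material
5 | ethyl (2E)-3-[4-(benzyloxy)-8-methoxynaphthalen-1-yl]prop-2-enoate | CCOC(=O)/C=C/c1ccc(OCc2ccccc2)c2cccc(OC)c12 | intermediate
6 | 2-bromobenzene-1,4-diol | Oc1ccc(O)c(Br)c1 | starting material
7 | 1,4-bis(benzyloxy)-2-bromobenzene | Brc1cc(OCc2ccccc2)ccc1OCc1ccccc1 | intermediate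
8 | 2-[2,5-bis(benzyloxy)phenyl]-4,4,5,5-tetramethyl-1,3,2-dioxaborolane | CC1(C)OB(OC1(C)C)c1cc(OCc2ccccc2)ccc1OCc1ccccc1 | intermediate
9 | ethyl (3S)-3-[2,5-bis(benzyloxy)phenyl]-3-[4-(benzyloxy)-8-methoxynaphthalen-1-yl]propanoate | CCOC(=O)C[C@H](c1cc(OCc2ccccc2)ccc1OCc1ccccc1)c1ccc(OCc2ccccc2)c2cccc(OC)c12 | intermediate
10 | lithium (4S)-4-[2,5-bis(benzyloxy)phenyl]-4-[4-(benzyloxy)-8-methoxynaphthalen-1-yl]-1,1-dibromobut-1-en-2-olate (lithium dibromoenolate) | [Li+].[O-]C(=C(Br)Br)C[C@H](c1cc(OCc2ccccc2)ccc1OCc1ccccc1)c1ccc(OCc2ccccc2)c2cccc(OC)c12 | intermediate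
11 | lithium (4S)-4-[2,5-bis(benzyloxy)phenyl]-4-[4-(benzyloxy)-8-methoxynaphthalen-1-yl]but-1-yn-1-olate (lithium ynolate) | [Li+].[O-]C#CC[C@H](c1cc(OCc2ccccc2)ccc1OCc1ccccc1)c1ccc(OCc2ccccc2)c2cccc(OC)c12 | intermediate
12 | {[(4S)-4-[2,5-bis(benzyloxy)phenyl]-4-[4-(benzyloxy)-8-methoxynaphthalen-1-yl]but-1-yn-1-yl]oxy}tri(propan-2-yl)silane | CC(C)[Si](OC#CC[C@H](c1cc(OCc2ccccc2)ccc1OCc1ccccc1)c1ccc(OCc2ccccc2)c2cccc(OC)c12)(C(C)C)C(C)C | intermediate
13 | {[(4S)-5,8-bis(benzyloxy)-4-[4-(benzyloxy)-8-methoxynaphthalen-1-yl]-3,4-dihydronaphthalen-1-yl]oxy}tri(propan-2-yl)silane (enol silyl ether) | COc1cccc2c(OCc3ccccc3)ccc([C@@H]3CC=C(O[Si](C(C)C)(C(C)C)C(C)C)c4c(OCc5ccccc5)ccc(OCc5ccccc5)c43)c12 | intermediate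
14 | (4S)-5,8-bis(benzyloxy)-4-[4-(benzyloxy)-8-methoxynaphthalen-1-yl]-3,4-dihydronaphthalen-1(2H)-one | COc1cccc2c(OCc3ccccc3)ccc([C@@H]3CCC(=O)c4c(OCc5ccccc5)ccc(OCc5ccccc5)c43)c12 | intermediate
15 | (4S)-5,8-dihydroxy-4-(4-hydroxy-8-methoxynaphthalen-1-yl)-3,4-dihydronaphthalen-1(2H)-one | COc1cccc2c(O)ccc([C@@H]3CCC(=O)c4c(O)ccc(O)c43)c12 | target

**Step count and risks**

Total step count: 9. Longest linear sequence: 7 (steps 1, 2, 3, 6, 7, 8, 9).

Steps most likely to fail:

Step 8. What may go wrong: the ketenium ion is taken by C2' of the more nucleophilic naphthalene or by the C5 ether oxygen, or the siloxy alkyne is lost by protodesilylation before it cyclizes. The fallback sets out from 9 and changes both the acyl donor and the order of deprotection and ring closure. The Kowalski homologation is run to the end with an acidic ethanol quench and should give ethyl (4S)-4-[2,5-bis(benzyloxy)phenyl]-4-[4-(benzyloxy)-8-methoxynaphthalen-1-yl]butanoate F1. LiOH in THF–water then gives (4S)-4-[2,5-bis(benzyloxy)phenyl]-4-[4-(benzyloxy)-8-methoxynaphthalen-1-yl]butanoic acid F2. Hydrogenolysis (H2, Pd/C) gives (4S)-4-(2,5-dihydroxyphenyl)-4-(4-hydroxy-8-methoxynaphthalen-1-yl)butanoic acid F3. Cyclodehydration of F3 in BF3·OEt2 at about 70 °C is a direct acylation of the free hydroquinone ortho to the C8 hydroxyl, possibly through the seven-membered aryl lactone and a Fries-type shift. It should give 15 directly, so the route is rejoined at 15.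

Step 6. What may go wrong: slow insertion and competing protodeboronation with two hindered partners, or poor facial selectivity. The fallback sets out from 5 and replaces catalyst control by auxiliary control. LiOH hydrolysis gives (2E)-3-[4-(benzyloxy)-8-methoxynaphthalen-1-yl]prop-2-enoic acid F4. Its mixed pivalic anhydride and the lithium salt of (4S)-4-phenyl-1,3-oxazolidin-2-one give (4S)-3-[(2E)-3-[4-(benzyloxy)-8-methoxynaphthalen-1-yl]prop-2-enoyl]-4-phenyl-1,3-oxazolidin-2-one F5. Bromide 7 and Mg give [2,5-bis(benzyloxy)phenyl]magnesium bromide F6. With CuBr·SMe2 in THF at −40 °C, F6 should add to the chelated imide anti to its phenyl group and give (4S)-3-[(3S)-3-[2,5-bis(benzyloxy)phenyl]-3-[4-(benzyloxy)-8-methoxynaphthalen-1-yl]propanoyl]-4-phenyl-1,3-oxazolidin-2-one F7. EtOMgBr in ethanol removes the auxiliary, and the route comes back at 9.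

Step 1. What may go wrong: attack at C2 ortho to the hydroxyl, double bromination, or oxidation to the quinone. The fallback sets out from 1 and fixes the position by oxidation state instead of by directing effects. PhI(OAc)2 in aqueous MeCN gives 5-methoxynaphthalene-1,4-dione F8, and Na2S2O4 reduces it to 5-methoxynaphthalene-1,4-diol F9. One equivalent of BnBr with K2CO3 should benzylate the hydroxyl that is not hydrogen-bonded to the peri methoxy group and give 4-(benzyloxy)-8-methoxynaphthalen-1-ol F10. Tf2O and pyridine give 4-(benzyloxy)-8-methoxynaphthalen-1-yl trifluoromethanesulfonate F11. A Heck reaction of F11 with 4 (Pd(OAc)2, PPh3, Et3N, DMF) brings the route back at 5.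

**Further compounds**

F1 | step 8 | ethyl (4S)-4-[2,5-bis(benzyloxy)phenyl]-4-[4-(benzyloxy)-8-methoxynaphthalen-1-yl]butanoate | CCOC(=O)CC[C@H](c1cc(OCc2ccccc2)ccc1OCc1ccccc1)c1ccc(OCc2ccccc2)c2cccc(OC)c12
F2 | step 8 | (4S)-4-[2,5-bis(benzyloxy)phenyl]-4-[4-(benzyloxy)-8-methoxynaphthalen-1-yl]butanoic acid | OC(=O)CC[C@H](c1cc(OCc2ccccc2)ccc1OCc1ccccc1)c1ccc(OCc2ccccc2)c2cccc(OC)c12
F3 | step 8 | (4S)-4-(2,5-dihydroxyphenyl)-4-(4-hydroxy-8-methoxynaphthalen-1-yl)butanoic acid | OC(=O)CC[C@H](c1cc(O)ccc1O)c1ccc(O)c2cccc(OC)c12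
F4 | step 6 | (2E)-3-[4-(benzyloxy)-8-methoxynaphthalen-1-yl]prop-2-enoic acid | OC(=O)/C=C/c1ccc(OCc2ccccc2)c2cccc(OC)c12
F5 | step 6 | (4S)-3-[(2E)-3-[4-(benzyloxy)-8-methoxynaphthalen-1-yl]prop-2-enoyl]-4-phenyl-1,3-oxazolidin-2-one | O=C(/C=C/c1ccc(OCc2ccccc2)c2cccc(OC)c12)N1[C@@H](c2ccccc2)COC1=O
F6 | step 6 | [2,5-bis(benzyloxy)phenyl]magnesium bromide | Br[Mg]c1cc(OCc2ccccc2)ccc1OCc1ccccc1
F7 | step 6 | (4S)-3-[(3S)-3-[2,5-bis(benzyloxy)phenyl]-3-[4-(benzyloxy)-8-methoxynaphthalen-1-yl]propanoyl]-4-phenyl-1,3-oxazolidin-2-one | O=C(C[C@H](c1cc(OCc2ccccc2)ccc1OCc1ccccc1)c1ccc(OCc2ccccc2)c2cccc(OC)c12)N1[C@@H](c2ccccc2)COC1=O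
F8 | step 1 | 5-methoxynaphthalene-1,4-dione | COc1cccc2C(=O)C=CC(=O)c12
F9 | step 1 | 5-methoxynaphthalene-1,4-diol | COc1cccc2c(O)ccc(O)c12
F10 | step 1 | 4-(benzyloxy)-8-methoxynaphthalen-1-ol | COc1cccc2c(OCc3ccccc3)ccc(O)c12
F11 | step 1 | 4-(benzyloxy)-8-methoxynaphthalen-1-yl trifluoromethanesulfonate | COc1cccc2c(OCc3ccccc3)ccc(OS(=O)(=O)C(F)(F)F)c12
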